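At early times the flask is a suspension: solid substrate and acid are present, none of the solid is in solution, and starting material enters at up to 0.135 mM/min, the dissolution coefficient times the solubility.

solid substrate 41 mM; acid 4.10 mM; time 40 min

* part of the solid substrate that has reacted (what has only dissolved counts as not reacted) at 40 min
* pH of the solution at 40 min

- acid is the free proton; pH is minus the decimal logarithm of its molar concentration
- percentages count the solid substrate that a species holds: one side product counts as two
- solid, in amounts per volume of the solution: solid substrate
- at the start none of the solid substrate is in solution
- what has only dissolved of solid substrate counts as not reacted
- run time (flask): 40 min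

    starting material + acid → weak acid + acid + target (k1 = 3.6 /M/s)
    weak acid ⇌ conjugate base + acid, settled at all times (K2 = 1.6 × 10⁻¹⁰ M)
    starting material → weak acid + target (k3 = 2.7 × 10⁻⁶ /s)
    target ⇌ isomer of the product (K4 = 0.29, k4 = 5.6 × 10⁻⁴ /s)
    solid substrate ⇌ starting material, rate k5*(cs5 - [starting material]) while solid is left; crystals form when [starting material] > cs5 (cs5 = 4.7 mM, k5 = 4.8 × 10⁻⁴ /s)
    starting material + target → side product (k6 = 0.0028 /M/s)

We follow this flask in slow motion. During the first minutes, two first-order constants act on starting material. The acid removes it with 0.886 /min (pseudo-first-order, since the acid step returns its acid), while dissolution has the slower coefficient 0.029 /min, which makes dissolution the rate-limiting step. Starting material climbs over a lag and stops where supply equals removal: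

lag = 1 / (dissolution coefficient + acid constant) = 1.09 min

c(starting material) = dissolution coefficient × solubility × lag = 0.148 mM

That level lies far below the solubility. Through the middle of the run, the feed 0.131 mM/min, the steady rate at which dissolved starting material is turned over, carries the reckoning. Target meanwhile passes into its isomer with a forward half-life of 21 min, but both count as reacted.

Towards the end, two side routes stay small. The uncatalysed step has a half-life of 71 h against 0.78 min for the acid step, and the side-product step removes starting material with 8.81 × 10⁻⁴ /min, far below the acid constant. Joining the two ends:

reacted = feed × (time − lag) = 5.10 mM, which is 12.4% of the charge

This is less than the 41 mM charged, so solid lasts through the run. The acid comes back from its step, and because the constant 1.6 × 10⁻¹⁰ M lies far below 4.10 mM, the weak acid adds little, so we commit to a pH of 2.39.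

The forecast reads 12.4% and pH 2.39, holding that “dissolution at nearly full driving force sets the rate”. The simulation gives 12.4% and pH 2.39.

At 40.0 min the simulated flask holds 0.361% of the charge as starting material, and our level was 0.361%. The same feed serves the neighbouring flask, left until 25 min with all amounts held. The feed times that time less the lag gives 3.13 mM, or 7.63% of the charge, and the simulation of that flask gives 7.64%. At its end, 92% of the charged solid substrate is still there, solid or dissolved.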